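Everything rests on disconnecting the C3–C4 bond of ring A. Ring B, with its C7=C8(C17) alkene, the C5 stereocentre and the C4 carbon attached to C5, is the skeleton of (S)-carvone, whose carbonyl (C9) lets C10 be alkylated twice. The precursor of the key step is a carvone carrying at C10 the C20 methyl and, trans to the isopropenyl group, a 3-oxopropyl arm (C1–C3). One iron-hydride hydrogen-atom transfer turns the isopropenyl carbon into the tertiary C4 radical, which closes ring A onto the aldehyde, giving the gem-dimethyl C4, the C3 carbinol and the trans-decalin together. C9 is then extended; the C30 acid is attached last.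

Key step: step 5

Assumption: the acyl residue is read as 30-hydroxytriacontanoyl (29 CH2 groups between C=O and OH). Labdane numbering (C1–C20) is used for all terpenoid compounds, and the target is the ent-labdane with 3R,5S,9R,10S,13E configuration.

Step 1
Reactants: 1 (S)-(+)-carvone
Product: 3 (5S)-6-methylcarvone as a mixture of C6 epimers, via carvone lithium dienolate 2 (not isolated)
Conditions: LDA, THF, −78 °C; MeI, −78 → 0 °C
Reagents that add atoms: methyl iodide, CI
Why: Kinetic α′-deprotonation of the enone followed by C-methylation (lithium enolate alkylation) brings in C20, and the configuration of the new centre does not matter because step 2 planarises it again.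

Step 2
Reactants: 3 (5S)-6-methylcarvone; 4 allyl bromide
Product: 6 (5R,6R)-6-allyl-6-methylcarvone (allyl trans to isopropenyl), via 6-methylcarvone lithium enolate 5 (not isolated)
Conditions: LDA, THF, −78 → 0 °C; 4, −78 °C → rt
Reagents that add atoms: none
Why: In this second enolate alkylation the isopropenyl group next to the tetrasubstituted enolate carbon stands pseudoaxial to relieve A(1,2) strain and shields its own face, so allyl bromide should enter anti to it and fix the quaternary C10 with C1 trans to C4 and C20 cis to C4.

Step 3
Reactants: 6 (5R,6R)-6-allyl-6-methylcarvone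
Product: 8 keto alcohol (3-hydroxypropyl arm on C10), via alkyl(disiamyl)borane 7 (not isolated)
Conditions: Sia2BH (1.1 equiv, made in situ from BH3·SMe2 and 2-methylbut-2-ene), THF, 0 °C; then 30% H2O2, pH 7 phosphate buffer, 0 °C → rt
Reagents that add atoms: hydrogen peroxide, OO
Why: Hydroboration–oxidation with a bulky dialkylborane, which takes the monosubstituted allyl terminus much faster than the 1,1-disubstituted isopropenyl alkene or the hindered conjugated ketone and puts boron on the terminal carbon, while peroxide at neutral pH avoids nucleophilic epoxidation of the enone.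

Step 4
Reactants: 8 keto alcohol
Product: 9 keto aldehyde (3-oxopropyl arm C1–C3 on C10)
Conditions: Dess–Martin periodinane, CH2Cl2, 0 °C → rt
Reagents that add atoms: none
Why: Dess–Martin oxidation stops at the aldehyde under neutral, non-aqueous conditions that leave the enone and the isopropenyl group alone, and no stereocentre next to a carbonyl group carries a hydrogen.

Step 5
Reactants: 9 keto aldehyde
Product: 12 ent-3β-hydroxy-11-nordrim-7-en-9-one (trans-decalin; equatorial 3-OH), via C4 tertiary radical 10 (not isolated), via C3 alkoxy radical 11 (not isolated)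
Conditions: Fe(acac)3 (0.3 equiv), PhSiH3 (2.5 equiv), degassed EtOH (0.02 M), 60 °C
Reagents that add atoms: none
Why: Fe(acac)3 and PhSiH3 in ethanol generate an iron hydride that hands H• to the terminal CH2 of the isopropenyl unit (Markovnikov MHAT), which makes C4 the tertiary radical 10 with both methyl groups in place. Ring A closes when 10 attacks the aldehyde carbon C3 in 6-exo-trig mode, and since this attack is reversible it is the rapid reduction of alkoxy radical 11 by iron(II) and its protonation by the solvent that carries the reaction to 12. The closest known reaction types are the iron-hydride HAT reductive cyclisation of alkene-tethered ketones and the intermolecular iron-HAT coupling of unactivated alkenes with aldehydes. The trans ring fusion is inherited, since C5 and C10 hold the two reacting arms trans-diequatorial on ring B, and C4 becomes quaternary but is not stereogenic. The only new stereocentre, C3, is set in the chair transition state, in which the carbonyl oxygen should point equatorially to avoid the axial hydrogens on C1 and C5, giving the equatorial 3R carbinol, with any axial epimer removed by chromatography. The step needs hydrogen-atom transfer to the isopropenyl alkene and not to the enone, which is secured by the electron-rich 1,1-disubstituted alkene against the electron-poor trisubstituted C7=C8, while attack of 10 on C7, C8 or C9 would give four-membered or strained bridged rings and high dilution suppresses intermolecular conjugate addition.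

Step 6
Reactants: 12 ent-3β-hydroxy-11-nordrim-7-en-9-one
Product: 13 3-O-TBS ether of 12
Conditions: TBSOTf, 2,6-lutidine, CH2Cl2, 0 °C
Reagents that add atoms: tert-butyldimethylsilyl triflate, CC(C)(C)[Si](C)(C)OS(=O)(=O)C(F)(F)F
Why: Silyl triflate silylation overcomes the hindrance of the carbinol next to the quaternary C4, and 2,6-lutidine is too weak a base to enolise a ketone that has no α-hydrogen.

Step 7
Reactants: 13 3-O-TBS enone
Product: 15 ent-3β-(TBSO)drima-7,9(11)-diene, via C9 β-hydroxysilane 14 (not isolated)
Conditions: TMSCH2Li, THF, −78 → 0 °C, H2O quench; crude carbinol, KH, THF, 0 °C → rt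
Reagents that add atoms: (trimethylsilyl)methyllithium, [Li]C[Si](C)(C)C
Why: Peterson olefination: the small and strongly nucleophilic silylmethyllithium should add 1,2 to the hindered enone, as simple organolithiums do with 6,6-dialkylcarvones, anti to the axial C20 methyl, and base-induced syn elimination from the potassium alkoxide can only give the 9(11)-methylene (C11) without acid that might isomerise the diene.

Step 8
Reactants: 15 ent-3β-(TBSO)drima-7,9(11)-diene
Product: 17 ent-3β-(TBSO)drimenol (C11 alcohol), via C11 B-alkyl-9-BBN 16 (not isolated)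
Conditions: 9-BBN, THF, rt → 45 °C; then aq NaOH, 30% H2O2, 0 °C → rt
Reagents that add atoms: hydrogen peroxide, OO
Why: Hydroboration–oxidation in which 9-BBN places boron on the terminal C11 of the 1,1-disubstituted alkene and ignores the trisubstituted C7=C8, and because the borane approaches anti to the axial C20 methyl, hydrogen arrives at C9 on the face of H5 and C11 ends up equatorial.

Step 9
Reactants: 17 ent-3β-(TBSO)drimenol
Product: 18 C11 iodide
Conditions: I2, PPh3, imidazole, CH2Cl2, 0 °C → rt
Reagents that add atoms: iodine, II
Why: Appel-type iodination (PPh3, I2, imidazole) replaces the activated primary hydroxyl by iodide under almost neutral conditions, so C9, the alkene and the silyl ether are not affected.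

Step 10
Reactants: 18 C11 iodide
Product: 20 14,15-dinorlabd-7-en-13-ol 3-O-TBS ether (C13 epimers), via C11 alkyllithium 19 (not isolated)
Conditions: t-BuLi (2.1 equiv), Et2O/pentane, −78 °C; then BF3·OEt2, (±)-propylene oxide, −78 °C
Reagents that add atoms: propylene oxide, CC1CO1
Why: Polarity reversal avoids an SN2 reaction at the β-branched C11, where E2 loss of the allylic H9 would compete: iodine–lithium exchange gives the primary alkyllithium, which opens the BF3-activated epoxide at its CH2 terminus (bringing C12, C13 and C16), and the two carbinol epimers converge in step 11.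

Step 11
Reactants: 20 secondary alcohol
Product: 21 14,15-dinorlabd-7-en-13-one 3-O-TBS ether (methyl ketone)
Conditions: Dess–Martin periodinane, CH2Cl2, rt
Reagents that add atoms: none
Why: Dess–Martin oxidation of the secondary alcohol removes the stereorandom carbinol centre, and C9 lies too far from the new ketone to epimerise.

Step 12
Reactants: 21 methyl ketone
Product: 22 ethyl ent-3β-(TBSO)labda-7,13E-dien-15-oate
Conditions: (EtO)2P(O)CH2CO2Et, NaH, THF, 0 → 50 °C; chromatography
Reagents that add atoms: triethyl phosphonoacetate, CCOC(=O)CP(=O)(OCC)OCC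
Why: Horner–Wadsworth–Emmons olefination of the methyl ketone puts the ester group trans to the larger CH2 substituent of C13, so the 13E enoate should prevail, and the Z isomer can be removed on silica.

Step 13
Reactants: 22 E-enoate
Product: 23 3-O-TBS ent-labda-7,13E-diene-3β,15-diol
Conditions: DIBAL-H (2.5 equiv), CH2Cl2, −78 °C; Rochelle salt work-up
Reagents that add atoms: none
Why: DIBAL-H reduces the conjugated ester by 1,2-hydride delivery to the allylic alcohol without touching the alkene geometry, the C7=C8 alkene or the silyl ether.

Step 14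
Reactants: 24 15-pentadecanolide
Product: 25 methyl 15-hydroxypentadecanoate
Conditions: MeOH, cat. H2SO4, reflux
Reagents that add atoms: methanol, CO
Why: Acid-catalysed transesterification in excess methanol opens the unstrained macrolactone to the hydroxy ester, which serves both C15 halves and makes a statistical monoprotection of a symmetrical diol unnecessary.

Step 15
Reactants: 25 methyl 15-hydroxypentadecanoate
Product: 26 methyl 15-(TBSO)pentadecanoate
Conditions: TBSCl, imidazole, DMF, rt
Reagents that add atoms: tert-butyldimethylsilyl chloride, CC(C)(C)[Si](C)(C)Cl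
Why: Imidazole-promoted silylation of an unhindered primary alcohol.

Step 16
Reactants: 26 methyl 15-(TBSO)pentadecanoate
Product: 27 15-(TBSO)pentadecanal
Conditions: DIBAL-H (1.05 equiv), CH2Cl2, −78 °C; MeOH quench at −78 °C
Reagents that add atoms: none
Why: Partial ester reduction with one equivalent of DIBAL-H, which at −78 °C halts at the aldehyde oxidation level until the cold quench.

Step 17
Reactants: 25 methyl 15-hydroxypentadecanoate
Product: 28 methyl 15-bromopentadecanoate
Conditions: CBr4, PPh3, CH2Cl2, 0 °C
Reagents that add atoms: carbon tetrabromide, BrC(Br)(Br)Br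
Why: Appel bromination converts the primary alcohol into the bromide under neutral conditions that spare the ester.

Step 18
Reactants: 28 methyl 15-bromopentadecanoate
Product: 29 (14-methoxycarbonyltetradecyl)triphenylphosphonium bromide
Conditions: PPh3, MeCN, reflux
Reagents that add atoms: triphenylphosphine, c1ccc(cc1)P(c1ccccc1)c1ccccc1
Why: SN2 quaternisation of triphenylphosphine by an unhindered primary bromide.

Step 19
Reactants: 29 phosphonium bromide; 27 15-(TBSO)pentadecanal
Product: 31 methyl (15Z)-30-(TBSO)triacont-15-enoate, via phosphonium ylide 30 (not isolated)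
Conditions: NaHMDS, THF, −78 → 0 °C; then 27, −78 °C → rt
Reagents that add atoms: none
Why: Wittig olefination with a non-stabilised ylide, formed because the hindered amide base removes the more acidic proton next to phosphorus and not the one next to the ester; the Z geometry expected is irrelevant since step 20 saturates the alkene.

Step 20
Reactants: 31 methyl (15Z)-30-(TBSO)triacont-15-enoate
Product: 32 methyl 30-(TBSO)triacontanoate
Conditions: H2 (1 atm), 10% Pd/C, EtOAc, rt
Reagents that add atoms: none
Why: Heterogeneous catalytic hydrogenation saturates the only alkene, and in ethyl acetate the silyl ether and the ester are inert.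

Step 21
Reactants: 32 methyl 30-(TBSO)triacontanoate
Product: 33 30-(TBSO)triacontanoic acid
Conditions: LiOH, THF/MeOH/H2O, 45 °C; aq KHSO4 to pH 4, 0 °C
Reagents that add atoms: lithium hydroxide, [Li+].[OH-]
Why: Saponification of the methyl ester, with a primary TBS ether that tolerates aqueous hydroxide and a brief, cold, mildly acidic work-up.

Step 22
Reactants: 23 allylic alcohol; 33 30-(TBSO)triacontanoic acid
Product: 34 bis-TBS ether of the target
Conditions: EDC·HCl, DMAP (cat.), CH2Cl2, rt
Reagents that add atoms: none
Why: Steglich-type carbodiimide/DMAP esterification acylates the only free hydroxyl, the primary allylic C15–OH, under neutral conditions that cannot ionise the allylic system.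

Step 23
Reactants: 34 bis-TBS ether
Product: 35 target CNP0303636.1
Conditions: HF·pyridine, pyridine, THF, 0 °C → rt
Reagents that add atoms: none
Why: Fluoride-driven cleavage of both Si–O bonds with pyridine-buffered HF, which is acidic enough for the hindered C3 ether yet leaves the allylic ester and the two trisubstituted alkenes intact.

Compound list
1 | (S)-(+)-carvone, (5S)-2-methyl-5-(prop-1-en-2-yl)cyclohex-2-en-1-one | CC1=CC[C@@H](CC1=O)C(C)=C | starting material
2 | lithium cross-conjugated dienolate of 1 (deprotonated at the ring CH2 next to C=O) | [Li+].CC1=CC[C@@H](C=C1[O-])C(C)=C | intermediate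
3 | (5S)-2,6-dimethyl-5-(prop-1-en-2-yl)cyclohex-2-en-1-one (6-methylcarvone, both C6 epimers) | CC1=CC[C@H](C(C)=C)C(C)C1=O | intermediate
4 | allyl bromide (C1–C3) | C=CCBr | starting material
5 | lithium enolate of 3 (tetrasubstituted enolate) | [Li+].CC1=CC[C@H](C(C)=C)C(C)=C1[O-] | intermediate
6 | (5R,6R)-6-allyl-2,6-dimethyl-5-(prop-1-en-2-yl)cyclohex-2-en-1-one, allyl trans and methyl cis to isopropenyl | CC1=CC[C@H](C(C)=C)[C@@](C)(CC=C)C1=O | intermediate
7 | bis(3-methylbutan-2-yl)borane adduct of 6 at the allyl terminus | CC1=CC[C@H](C(C)=C)[C@@](C)(CCCB(C(C)C(C)C)C(C)C(C)C)C1=O | intermediate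
8 | (5R,6R)-6-(3-hydroxypropyl)-2,6-dimethyl-5-(prop-1-en-2-yl)cyclohex-2-en-1-one | CC1=CC[C@H](C(C)=C)[C@@](C)(CCCO)C1=O | intermediate
9 | 3-[(1R,6R)-1,3-dimethyl-2-oxo-6-(prop-1-en-2-yl)cyclohex-3-en-1-yl]propanal (keto aldehyde) | CC1=CC[C@H](C(C)=C)[C@@](C)(CCC=O)C1=O | intermediate
10 | tertiary C4 radical (2-propyl radical on C5 of 9) | CC1=CC[C@H]([C](C)C)[C@@](C)(CCC=O)C1=O | intermediate
11 | C3 alkoxy radical of the closed trans-decalin | CC1=CC[C@@H]2C(C)(C)[C@H]([O])CC[C@@]2(C)C1=O | intermediate
12 | ent-3β-hydroxy-11-nordrim-7-en-9-one (3R,5R,10R; trans-decalin, equatorial 3-OH cis to C20, H5 on the opposite face) | CC1=CC[C@@H]2C(C)(C)[C@H](O)CC[C@@]2(C)C1=O | intermediate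
13 | 3-O-TBS ether of 12 | CC1=CC[C@@H]2C(C)(C)[C@H](O[Si](C)(C)C(C)(C)C)CC[C@@]2(C)C1=O | intermediate
14 | C9 tertiary carbinol bearing CH2SiMe3 (CH2SiMe3 anti to C20; this centre is lost again) | CC1=CC[C@@H]2C(C)(C)[C@H](O[Si](C)(C)C(C)(C)C)CC[C@@]2(C)[C@@]1(O)C[Si](C)(C)C | intermediate
15 | ent-3β-(TBSO)drima-7,9(11)-diene | CC1=CC[C@@H]2C(C)(C)[C@H](O[Si](C)(C)C(C)(C)C)CC[C@@]2(C)C1=C | intermediate
16 | C11 B-alkyl-9-borabicyclo[3.3.1]nonane (H9 cis to H5) | CC1=CC[C@@H]2C(C)(C)[C@H](O[Si](C)(C)C(C)(C)C)CC[C@@]2(C)[C@@H]1CB3C4CCCC3CCC4 | intermediate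
17 | ent-3β-(TBSO)drimenol (C11, C20 and O3 on one face, H5 and H9 on the other) | CC1=CC[C@@H]2C(C)(C)[C@H](O[Si](C)(C)C(C)(C)C)CC[C@@]2(C)[C@@H]1CO | intermediate
18 | ent-3β-(TBSO)-11-iododrim-7-ene | CC1=CC[C@@H]2C(C)(C)[C@H](O[Si](C)(C)C(C)(C)C)CC[C@@]2(C)[C@@H]1CI | intermediate
19 | C11 alkyllithium from 18 | CC1=CC[C@@H]2C(C)(C)[C@H](O[Si](C)(C)C(C)(C)C)CC[C@@]2(C)[C@@H]1C[Li] | intermediate
20 | ent-3β-(TBSO)-14,15-dinorlabd-7-en-13-ol (both C13 epimers) | CC1=CC[C@@H]2C(C)(C)[C@H](O[Si](C)(C)C(C)(C)C)CC[C@@]2(C)[C@@H]1CCC(C)O | intermediate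
21 | ent-3β-(TBSO)-14,15-dinorlabd-7-en-13-one | CC1=CC[C@@H]2C(C)(C)[C@H](O[Si](C)(C)C(C)(C)C)CC[C@@]2(C)[C@@H]1CCC(C)=O | intermediate
22 | ethyl ent-3β-(TBSO)labda-7,13E-dien-15-oate | CC1=CC[C@@H]2C(C)(C)[C@H](O[Si](C)(C)C(C)(C)C)CC[C@@]2(C)[C@@H]1CC/C(C)=C/C(=O)OCC | intermediate
23 | 3-O-TBS ent-labda-7,13E-diene-3β,15-diol | CC1=CC[C@@H]2C(C)(C)[C@H](O[Si](C)(C)C(C)(C)C)CC[C@@]2(C)[C@@H]1CC/C(C)=C/CO | intermediate
24 | 15-pentadecanolide (oxacyclohexadecan-2-one) | O=C1CCCCCCCCCCCCCCO1 | starting material
25 | methyl 15-hydroxypentadecanoate | COC(=O)CCCCCCCCCCCCCCO | intermediate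
26 | methyl 15-(tert-butyldimethylsilyloxy)pentadecanoate | COC(=O)CCCCCCCCCCCCCCO[Si](C)(C)C(C)(C)C | intermediate
27 | 15-(tert-butyldimethylsilyloxy)pentadecanal | CC(C)(C)[Si](C)(C)OCCCCCCCCCCCCCCC=O | intermediate
28 | methyl 15-bromopentadecanoate | COC(=O)CCCCCCCCCCCCCCBr | intermediate
29 | (14-methoxycarbonyltetradecyl)triphenylphosphonium bromide | COC(=O)CCCCCCCCCCCCCC[P+](c1ccccc1)(c1ccccc1)c1ccccc1.[Br-] | intermediate
30 | ylide of 29 | COC(=O)CCCCCCCCCCCCCC=P(c1ccccc1)(c1ccccc1)c1ccccc1 | intermediate
31 | methyl (15Z)-30-(tert-butyldimethylsilyloxy)triacont-15-enoate | CC(C)(C)[Si](C)(C)OCCCCCCCCCCCCCC/C=C\CCCCCCCCCCCCCC(=O)OC | intermediate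
32 | methyl 30-(tert-butyldimethylsilyloxy)triacontanoate | CC(C)(C)[Si](C)(C)OCCCCCCCCCCCCCCCCCCCCCCCCCCCCCC(=O)OC | intermediate
33 | 30-(tert-butyldimethylsilyloxy)triacontanoic acid | CC(C)(C)[Si](C)(C)OCCCCCCCCCCCCCCCCCCCCCCCCCCCCCC(=O)O | intermediate
34 | ent-3β-(TBSO)labda-7,13E-dien-15-yl 30-(TBSO)triacontanoate | CC1=CC[C@@H]2C(C)(C)[C@H](O[Si](C)(C)C(C)(C)C)CC[C@@]2(C)[C@@H]1CC/C(C)=C/COC(=O)CCCCCCCCCCCCCCCCCCCCCCCCCCCCCO[Si](C)(C)C(C)(C)C | intermediate
35 | CNP0303636.1, (3R,5S,9R,10S)-3-hydroxylabda-7,13E-dien-15-yl 30-hydroxytriacontanoate (ent-3β-hydroxy series) | CC1=CC[C@@H]2C(C)(C)[C@H](O)CC[C@@]2(C)[C@@H]1CC/C(C)=C/COC(=O)CCCCCCCCCCCCCCCCCCCCCCCCCCCCCO | target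

Total step count: 23.
Longest linear sequence: 15 steps (steps 1–13, 22 and 23). The C30 acid branch contributes steps 14–21.

Steps most likely to fail

Step 5 (key step).
- **Risk:** The attack of the C4 radical on the aldehyde is reversible. If fragmentation of the alkoxy radical outruns its reduction, the sequence drains into plain hydrogenation of the isopropenyl group. Silane reduction or acetalisation of the aldehyde, or weak facial control at C3, would add to the loss.
- **Fallback:** The acceptor is changed to a nitrile and C3 is set afterwards by hydride.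
  - Starting from 9, iodine in aqueous ammonia/THF should give the keto nitrile F1.
  - Under the same Fe(acac)3/PhSiH3 conditions, the known HAT cyclisation of alkenes onto nitriles should give the cyclic N–H ketimine F2. This closure is 6-exo-dig and far less reversible, and the nitrile is inert to silane and ethanol.
  - Mildly acidic aqueous work-up should hydrolyse it to the 3,9-dione F3.
  - NaBH4 in CH2Cl2/MeOH at −78 °C should reduce the saturated C3 ketone ahead of the conjugated, doubly flanked C9 ketone. Axial hydride delivery gives the equatorial alcohol, and the route is rejoined at 12.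

Step 7.
- **Risk:** Shielding of the C9 carbonyl by the quaternary C10 and the C17 methyl may slow the 1,2-addition so much that γ-deprotonation of the enone takes over and the ketone is merely recovered.
- **Fallback:** Carbanion addition/elimination is replaced by a titanium methylidene. Heating 13 with dimethyltitanocene (Petasis reagent) in toluene at about 75 °C supplies a small, non-basic, oxophilic carbene. It methylenates hindered and enolisable ketones by a [2+2]/cycloreversion sequence. This leads from 13 directly to 15 and makes no new compound (F0).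

Step 3.
- **Risk:** Chemoselectivity may erode through competing hydroboration of the isopropenyl group or 1,2-reduction of the ketone.
- **Fallback:** Boron chemistry is abandoned for an aldehyde-selective, nitrite-modified Wacker oxidation (PdCl2(PhCN)2, CuCl2, AgNO2, t-BuOH/MeNO2, O2, rt). Only the monosubstituted alkene engages palladium(II), and the quaternary neighbour favours attack at the terminus. It sets out from 6, bypasses 8, comes back at 9 and makes no new compound (F0).

Further compounds
F1 | step 5 | keto nitrile, analogue of 9 with CH2CH2C≡N in place of CH2CH2CHO | CC1=CC[C@H](C(C)=C)[C@@](C)(CCC#N)C1=O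
F2 | step 5 | ent-3-imino-11-nordrim-7-en-9-one (N–H ketimine, hydrolysed on work-up) | CC1=CC[C@@H]2C(C)(C)C(=N)CC[C@@]2(C)C1=O
F3 | step 5 | ent-11-nordrim-7-ene-3,9-dione | CC1=CC[C@@H]2C(C)(C)C(=O)CC[C@@]2(C)C1=O
F0 | step 7 | none | none
F0 | step 3 | none | none
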